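**Retrosynthetic overview**
- Ring C (the chroman pyran) is closed last by intramolecular Mitsunobu O-alkylation of a phenol/primary-alcohol diol; both silyl ethers are removed in the same flask.
- The diol comes from hydride opening of an (R)-3-aryl-dihydrocoumarin. Its C3–C1' bond is the key bond: a racemic 3-bromo-dihydrocoumarin (lactone α-carbon made electrophilic, an enolonium equivalent) is joined to the arylzinc of ring B by a nickel/pybox stereoconvergent coupling that sets C3.
- The bromolactone comes from 7-hydroxy-5-methoxychroman-2-one, made from 5-methoxyresorcinol and acrylic acid (Friedel–Crafts/lactonisation).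
- The arylzinc comes from 8-bromo-2,2-dimethyl-5-silyloxy-2H-chromene, made from 4-bromoresorcinol and 3-methylbut-2-enal.
- Ring order: lactone ring on ring A and dimethylpyran ring D on ring B are built separately, the fragments are coupled, the lactone is opened, and ring C is closed.

The sense of induction in step 5 is not assigned in advance. The ligand is Ph-pybox = 2,6-bis(4-phenyl-4,5-dihydro-1,3-oxazol-2-yl)pyridine; the antipode that gives the (3R) lactone is the one used, and is identified on the first run by chiral HPLC/ECD. All starting materials (1, 2, 7, 9) are catalogue chemicals.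

**Step 1**
Reactants: 1 5-methoxyresorcinol; 2 acrylic acid
Product: 3 7-hydroxy-5-methoxychroman-2-one
Conditions: 1 (1.2 equiv), 2 (1.0 equiv), Amberlyst-15 (polystyrene-SO3H resin), toluene, reflux, Dean–Stark
Reagents that add atoms: none
Why: Acid-catalysed Friedel–Crafts hydroarylation of acrylic acid followed by lactonisation; C-alkylation goes mainly para to a free OH (C4/C6 of 1, two equivalent sites), where only the neighbouring OH can lactonise, giving the 5-methoxy-7-hydroxy pattern, and the minor 5-hydroxy-7-methoxy isomer is removed by crystallisation/chromatography.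

**Step 2**
Reactants: 3 7-hydroxy-5-methoxychroman-2-one
Product: 6 rac-3-bromo-7-[(tert-butyldimethylsilyl)oxy]-5-methoxychroman-2-one, via silyl ether lactone 4 (not isolated), via ketene silyl acetal 5 (not isolated)
Conditions: TBSOTf (2.3 equiv), Et3N (2.4 equiv), CH2Cl2, 0 °C → rt; then NBS (1.05 equiv), −78 °C; cold pH 7 buffer quench
Reagents that add atoms: tert-butyldimethylsilyl trifluoromethanesulfonate (TBSOTf), CC(C)(C)[Si](C)(C)OS(=O)(=O)C(F)(F)F; N-bromosuccinimide (NBS), O=C1CCC(=O)N1Br
Why: Phenol O-silylation and soft enolisation of the activated aryl lactone give ketene silyl acetal 5, whose α-bromination by NBS at −78 °C outpaces ring bromination; the product is deliberately racemic because step 5 is stereoconvergent.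

**Step 3**
Reactants: 7 4-bromoresorcinol
Product: 8 2-bromo-5-[(triisopropylsilyl)oxy]phenol
Conditions: TIPSCl (1.0 equiv), imidazole, CH2Cl2/DMF, 0 °C
Reagents that add atoms: triisopropylsilyl chloride (TIPSCl), CC(C)[Si](Cl)(C(C)C)C(C)C
Why: Sterically controlled mono-silylation: the bulky silyl chloride takes the unhindered OH para to bromine and leaves the OH flanked by bromine free.

**Step 4**
Reactants: 8 2-bromo-5-[(triisopropylsilyl)oxy]phenol; 9 3-methylbut-2-enal
Product: 10 8-bromo-2,2-dimethyl-5-[(triisopropylsilyl)oxy]-2H-chromene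
Conditions: 9 (2 equiv), PhB(OH)2 (1.0 equiv, recovered), AcOH (cat.), toluene, reflux, Dean–Stark
Reagents that add atoms: none
Why: Phenylboronic acid-templated ortho-hydroxyalkylation at the only free ortho position gives a benzodioxaborin that fragments to an ortho-quinone methide and closes by oxa-6π electrocyclisation (chromene annulation), so the pyran oxygen is necessarily the one next to the bromine-bearing carbon.

**Step 5**
Reactants: 10 8-bromo-2,2-dimethyl-5-[(triisopropylsilyl)oxy]-2H-chromene; 6 rac-3-bromo-7-[(tert-butyldimethylsilyl)oxy]-5-methoxychroman-2-one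
Product: 13 (3R)-7-[(tert-butyldimethylsilyl)oxy]-3-{2,2-dimethyl-5-[(triisopropylsilyl)oxy]-2H-chromen-8-yl}-5-methoxychroman-2-one, via aryl Grignard reagent 11 (not isolated), via arylzinc iodide 12 (not isolated)
Conditions: 10 (1.5 equiv), Mg, THF, 40 °C; ZnI2, THF, 0 °C; then 6 (1.0 equiv), NiCl2·DME (10 mol %), Ph-pybox (13 mol %) as the single enantiomer giving (3R)-13, DME/THF, −30 °C; aq. NH4Cl
Reagents that add atoms: none
Why: Proposed new method: a monovalent nickel–aryl species abstracts bromine from either enantiomer of 6 to give a planar lactone α-radical, which is captured by the chiral divalent aryl–nickel pybox complex and reductively eliminated from trivalent nickel, so the ligand alone sets C3 as R; the base-free −30 °C conditions keep the acidic tertiary centre from racemising; closest known reaction types are the nickel/pybox stereoconvergent Negishi α-arylation of racemic α-bromo ketones and the nickel/diamine arylation of racemic α-bromo aryl esters.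

**Step 6**
Reactants: 13 (3R)-7-[(tert-butyldimethylsilyl)oxy]-3-{2,2-dimethyl-5-[(triisopropylsilyl)oxy]-2H-chromen-8-yl}-5-methoxychroman-2-one
Product: 14 5-[(tert-butyldimethylsilyl)oxy]-2-[(2R)-2-{2,2-dimethyl-5-[(triisopropylsilyl)oxy]-2H-chromen-8-yl}-3-hydroxypropyl]-3-methoxyphenol
Conditions: LiBH4 (2 equiv), THF, −20 → 0 °C; aq. NH4Cl
Reagents that add atoms: none
Why: Hydride reduction of the activated aryl lactone to phenol plus primary alcohol is fast and essentially non-basic, so the α-aryl centre is carried through unchanged (R) and is no longer acidic afterwards; silyl ethers and the chromene alkene are inert.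

**Step 7**
Reactants: 14 5-[(tert-butyldimethylsilyl)oxy]-2-[(2R)-2-{2,2-dimethyl-5-[(triisopropylsilyl)oxy]-2H-chromen-8-yl}-3-hydroxypropyl]-3-methoxyphenol
Product: 16 (3R)-3-(5-hydroxy-2,2-dimethyl-2H-chromen-8-yl)-5-methoxychroman-7-ol, via bis-silyl isoflavan 15 (not isolated)
Conditions: PPh3 (1.3 equiv), DIAD (1.3 equiv), THF, 0 °C → rt; then TBAF (2.5 equiv), AcOH (2.5 equiv), 0 °C → rt
Reagents that add atoms: none
Why: Intramolecular Mitsunobu etherification closes ring C by SN2 attack of the only free phenol on the activated primary carbon (the stereocentre is not touched and stays R), and buffered fluoride then cleaves both aryl silyl ethers without affecting the chromene.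

**Compound list**
1 | 5-methoxyresorcinol (5-methoxybenzene-1,3-diol) | COc1cc(O)cc(O)c1 | starting material
2 | acrylic acid | C=CC(=O)O | starting material
3 | 7-hydroxy-5-methoxychroman-2-one | COc1cc(O)cc2OC(=O)CCc12 | intermediate
4 | 7-[(tert-butyldimethylsilyl)oxy]-5-methoxychroman-2-one (not isolated) | COc1cc(O[Si](C)(C)C(C)(C)C)cc2OC(=O)CCc12 | intermediate
5 | 2,7-bis[(tert-butyldimethylsilyl)oxy]-5-methoxy-4H-chromene, ketene silyl acetal (not isolated) | COc1cc(O[Si](C)(C)C(C)(C)C)cc2OC(O[Si](C)(C)C(C)(C)C)=CCc12 | intermediate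
6 | rac-3-bromo-7-[(tert-butyldimethylsilyl)oxy]-5-methoxychroman-2-one | COc1cc(O[Si](C)(C)C(C)(C)C)cc2OC(=O)C(Br)Cc12 | intermediate
7 | 4-bromoresorcinol (4-bromobenzene-1,3-diol) | Oc1ccc(Br)c(O)c1 | starting material
8 | 2-bromo-5-[(triisopropylsilyl)oxy]phenol | Oc1cc(O[Si](C(C)C)(C(C)C)C(C)C)ccc1Br | intermediate
9 | 3-methylbut-2-enal | CC(C)=CC=O | starting material
10 | 8-bromo-2,2-dimethyl-5-[(triisopropylsilyl)oxy]-2H-chromene | CC1(C)C=Cc2c(O[Si](C(C)C)(C(C)C)C(C)C)ccc(Br)c2O1 | intermediate
11 | {2,2-dimethyl-5-[(triisopropylsilyl)oxy]-2H-chromen-8-yl}magnesium bromide (not isolated) | Br[Mg]c1ccc(O[Si](C(C)C)(C(C)C)C(C)C)c2C=CC(C)(C)Oc12 | intermediate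
12 | {2,2-dimethyl-5-[(triisopropylsilyl)oxy]-2H-chromen-8-yl}zinc iodide (not isolated) | I[Zn]c1ccc(O[Si](C(C)C)(C(C)C)C(C)C)c2C=CC(C)(C)Oc12 | intermediate
13 | (3R)-7-[(tert-butyldimethylsilyl)oxy]-3-{2,2-dimethyl-5-[(triisopropylsilyl)oxy]-2H-chromen-8-yl}-5-methoxychroman-2-one | COc1cc(O[Si](C)(C)C(C)(C)C)cc2c1C[C@H](c1ccc(O[Si](C(C)C)(C(C)C)C(C)C)c3c1OC(C)(C)C=C3)C(=O)O2 | intermediate
14 | 5-[(tert-butyldimethylsilyl)oxy]-2-[(2R)-2-{2,2-dimethyl-5-[(triisopropylsilyl)oxy]-2H-chromen-8-yl}-3-hydroxypropyl]-3-methoxyphenol | COc1cc(O[Si](C)(C)C(C)(C)C)cc(O)c1C[C@H](c1ccc(O[Si](C(C)C)(C(C)C)C(C)C)c2c1OC(C)(C)C=C2)CO | intermediate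
15 | (3R)-7-[(tert-butyldimethylsilyl)oxy]-3-{2,2-dimethyl-5-[(triisopropylsilyl)oxy]-2H-chromen-8-yl}-5-methoxychroman (not isolated) | COc1cc(O[Si](C)(C)C(C)(C)C)cc2c1C[C@H](c1ccc(O[Si](C(C)C)(C(C)C)C(C)C)c3c1OC(C)(C)C=C3)CO2 | intermediate
16 | (3R)-3-(5-hydroxy-2,2-dimethyl-2H-chromen-8-yl)-5-methoxychroman-7-ol (CNP0320659.1) | COc1cc(O)cc2c1C[C@H](c1ccc(O)c3c1OC(C)(C)C=C3)CO2 | target

**Totals**
Total step count: 7. Longest linear sequence: 5 (steps 1, 2, 5, 6, 7, or equally 3, 4, 5, 6, 7). Enantiomeric purity is measured on 13 and 14 by chiral HPLC; 14 is the point for upgrading by crystallisation if needed.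

**Three steps most likely to fail, each with a fallback**

Step 5 (key coupling). A cyclic α-bromo aryl ester is an untested substrate class, the arylzinc carries an ortho oxygen substituent, and HBr loss from 6 to the coumarin competes. The fallback moves the polarity reversal from the lactone to the aryl group; it sets out from 10 and from 3, and comes back at 13. The Grignard reagent 11 made from 10 is quenched with B(OMe)3 and aqueous HCl to give {2,2-dimethyl-5-[(triisopropylsilyl)oxy]-2H-chromen-8-yl}boronic acid F1. Boron-to-iodine exchange with MesI(OAc)2/BF3·OEt2 in CH2Cl2 at −78 → 0 °C (kept cold to spare the chromene alkene), followed by an aqueous NaOTf wash, gives {2,2-dimethyl-5-[(triisopropylsilyl)oxy]-2H-chromen-8-yl}(2,4,6-trimethylphenyl)iodonium trifluoromethanesulfonate F2. Compound 3 is converted as in step 2 into ketene silyl acetal 5, which is this time isolated by non-aqueous work-up before any NBS is added. Acetal 5 is then arylated with F2 under Cu(OTf)2/chiral Ph-box catalysis in CH2Cl2 at −20 °C. The electrophilic aryl–copper species transfers the less hindered chromenyl group (mesityl stays on iodine) to the ketene acetal face selected by the ligand, under base-free conditions, to give 13.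

Step 1 (regiochemistry of the annulation). If the 5-hydroxy-7-methoxy lactone dominates or cannot be separated, the fallback sets out from 1 and comes back at 3. Vilsmeier–Haack formylation (POCl3, DMF, MeCN, 0 °C → rt, aqueous hydrolysis) gives 2,4-dihydroxy-6-methoxybenzaldehyde F3; this isomer is expected to be the major one and is easily told apart from the 2,6-dihydroxy isomer (one chelated OH against two). Wittig olefination with Ph3P=CHCO2Et in N,N-diethylaniline at reflux gives ethyl (E)-3-(2,4-dihydroxy-6-methoxyphenyl)prop-2-enoate F4 (not isolated), which isomerises and lactonises in the same pot to 7-hydroxy-5-methoxy-2H-chromen-2-one F5. Hydrogenation (H2, Pd/C, EtOAc, rt) of the coumarin double bond gives 3.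

Step 4 (chromene annulation next to the bulky silyl ether). If direct C-alkylation at the crowded ortho position fails, the fallback sets out from 8 and comes back at 10. O-Alkylation with 3-chloro-3-methylbut-1-yne (K2CO3, KI, acetone, reflux) gives 1-bromo-2-[(2-methylbut-3-yn-2-yl)oxy]-4-[(triisopropylsilyl)oxy]benzene F6. Heating F6 in N,N-diethylaniline at 150–180 °C triggers an aromatic propargyl Claisen rearrangement into the only free ortho position, then a [1,5]-H shift and oxa-6π electrocyclisation, to give 10.

**Further compounds**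
F1 | step 5 | {2,2-dimethyl-5-[(triisopropylsilyl)oxy]-2H-chromen-8-yl}boronic acid | OB(O)c1ccc(O[Si](C(C)C)(C(C)C)C(C)C)c2C=CC(C)(C)Oc12
F2 | step 5 | {2,2-dimethyl-5-[(triisopropylsilyl)oxy]-2H-chromen-8-yl}(2,4,6-trimethylphenyl)iodonium trifluoromethanesulfonate | Cc1cc(C)c([I+]c2ccc(O[Si](C(C)C)(C(C)C)C(C)C)c3C=CC(C)(C)Oc23)c(C)c1.[O-]S(=O)(=O)C(F)(F)F
F3 | step 1 | 2,4-dihydroxy-6-methoxybenzaldehyde | COc1cc(O)cc(O)c1C=O
F4 | step 1 | ethyl (E)-3-(2,4-dihydroxy-6-methoxyphenyl)prop-2-enoate (not isolated) | CCOC(=O)/C=C/c1c(O)cc(O)cc1OC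
F5 | step 1 | 7-hydroxy-5-methoxy-2H-chromen-2-one | COc1cc(O)cc2oc(=O)ccc12
F6 | step 4 | 1-bromo-2-[(2-methylbut-3-yn-2-yl)oxy]-4-[(triisopropylsilyl)oxy]benzene | C#CC(C)(C)Oc1cc(O[Si](C(C)C)(C(C)C)C(C)C)ccc1Br
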